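**Plan**
- Retrosynthesis cuts, in order: the C6–OMe bond (methanol replaces an anomeric chiral acyloxy group); both ring C–O bonds, C3–O2 and C6–O1, together (retro-[4+2] of dioxygen) to an open-chain (3E,5Z)-dienol ester; the enol O–acyl bond; the C6–C7 bond (acyl chloride plus hexadecyl Grignard reagent).
- Enabling feature: the ring is a 3,6-dihydro-1,2-dioxin, with O1–O2 bonded to C3 and C6 and the C4=C5 alkene between them. This is the Diels–Alder retron of O2 on a C3=C4–C5=C6 diene, and C6, being a ketal carbon, can enter as the oxygen-bearing terminus of a dienol derivative.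
- Forward: the C22 chain is joined first (C6 half-ester plus C16), the ketone is made into a dienol ester, the only ring is closed by singlet-oxygen cycloaddition, and the methoxy group is put on last.
- Stereochemistry: C3 comes from facial control by an O-methylmandeloyl group on the dienol oxygen, with the facial diastereomers separated at the cycloadduct stage. C6 is set last, by methanol capture of the ring peroxycarbenium ion under equilibrating acid; the 6R anomer is isolated by chromatography and the remaining material is equilibrated again.

Key step: step 6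

Assumption: the acyl group is taken to stand perpendicular to the diene with the carbinol H of the auxiliary turned toward the diene, and whichever antipode of the acid covers the C6-si face and leads to 3S is used; the facial diastereomers are separable in any case.

**Step 1**
Reactants: 1 dimethyl (3E)-hex-3-enedioate
Product: 2 (3E)-6-methoxy-6-oxohex-3-enoic acid
Conditions: NaOH (1.0 equiv, dilute aq.), THF–H2O, 0 °C; then 1 M HCl
Reagents that add atoms: sodium hydroxide, [Na+].[OH-]
Why: Half-saponification of a symmetric diester, in which the first-formed carboxylate is water-bound and electrostatically shielded so the second ester should survive one equivalent of hydroxide, while the short time at 0 °C limits migration of the C3=C4 bond into conjugation.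

**Step 2**
Reactants: 3 1-bromohexadecane
Product: 4 hexadecylmagnesium bromide (titrated THF solution)
Conditions: Mg turnings, cat. I2, THF, reflux
Reagents that add atoms: magnesium, [Mg]
Why: Grignard formation by insertion of magnesium into the primary C–Br bond.

**Step 3**
Reactants: 2 (3E)-6-methoxy-6-oxohex-3-enoic acid; 4 hexadecylmagnesium bromide
Product: 6 methyl (3E)-6-oxodocos-3-enoate, via acid chloride 5 (not isolated)
Conditions: (COCl)2, cat. DMF, CH2Cl2, 0 °C to rt, evaporate; then 4 (1.05 equiv), Fe(acac)3 (3 mol %), THF, −78 °C
Reagents that add atoms: none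
Why: Acid chloride formation followed by iron-catalysed Kumada-type acylation at −78 °C, where the organoiron species should couple with the acyl chloride faster than the Grignard reagent attacks the methyl ester or the product ketone or deprotonates the β,γ-unsaturated acyl chloride.

**Step 4**
Reactants: 7 2-methoxy-2-phenylacetic acid, in the enantiomer that leads to the 3S series in step 6
Product: 8 2-methoxy-2-phenylacetyl chloride
Conditions: (COCl)2 (1.3 equiv), cat. DMF, CH2Cl2, 0 °C to rt; evaporate and use at once
Reagents that add atoms: oxalyl chloride, O=C(Cl)C(Cl)=O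
Why: Standard acid chloride formation under base-free conditions, so the α-stereocentre should be retained.

**Step 5**
Reactants: 6 methyl (3E)-6-oxodocos-3-enoate; 8 2-methoxy-2-phenylacetyl chloride
Product: 10 methyl (3E,5Z)-6-[(2-methoxy-2-phenylacetyl)oxy]docosa-3,5-dienoate, via potassium dienolate 9 (not isolated)
Conditions: KN(SiMe3)2 (1.05 equiv), THF, −78 °C; then 8 (1.1 equiv), −78 to −40 °C
Reagents that add atoms: none
Why: Kinetic deprotonation at C5, the only position activated by both the ketone and the C3=C4 bond, should give the Z(O) dienolate (oxygen cis to the vinyl group, the alternative suffering A(1,3) strain between C7H2 and C4–H), and O-acylation of the potassium enolate by the acid chloride (enol ester formation) fixes the 3E,5Z dienol ester.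

**Step 6**
Reactants: 10 methyl (3E,5Z)-6-[(2-methoxy-2-phenylacetyl)oxy]docosa-3,5-dienoate
Product: 11 methyl 2-{(3S,6R)-6-hexadecyl-6-[(2-methoxy-2-phenylacetyl)oxy]-3,6-dihydro-1,2-dioxin-3-yl}acetate
Conditions: O2 (1 atm), tetraphenylporphyrin (0.5 mol %), CH2Cl2, −40 °C, visible light (white LED); chromatography on neutral silica at 0 °C without amine additives
Reagents that add atoms: dioxygen, O=O
Why: Sensitised singlet oxygen adds suprafacially across C3 and C6 of the s-cis (3E,5Z)-diene in a [4+2] (hetero-Diels–Alder) cycloaddition, forming both ring C–O bonds and shifting the alkene to C4=C5 in one event. The closest known reaction type is the photooxygenation of acyclic 1-alkoxy- and 1-acyloxy-1,3-dienes to 3,6-dihydro-1,2-dioxins, including auxiliary-controlled versions on chiral dienes. The six-membered ring closes by this 4π+2π cycloaddition mode (concerted or by collapse of a perepoxide), not by a polar cyclisation. C3 (S) is set by the O-methylmandeloyl group, chosen in the enantiomer whose acyl C=O should lie over the C6-si face and leave the C3-si/C6-re face open; C6 (R, acyloxy trans to the side chain) follows from suprafacial addition to the 5Z enol geometry and is in any case set anew in step 7. The step needs [4+2] to outrun ene hydroperoxidation (C2–H, C7–H) and dioxetane formation at C5=C6; the acyloxy group makes the enol π bond much less nucleophilic than an enol ether, and the inside substituent at C6 is only an oxygen atom, so the s-cis diene stays reachable. The minor facial diastereomer is removed by chromatography at this stage, so the C3 purity does not rest on the size of the facial bias.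

**Step 7**
Reactants: 11 methyl 2-{(3S,6R)-6-hexadecyl-6-[(2-methoxy-2-phenylacetyl)oxy]-3,6-dihydro-1,2-dioxin-3-yl}acetate
Product: 12 methyl 2-[(3S,6R)-6-hexadecyl-6-methoxy-3,6-dihydro-1,2-dioxin-3-yl]acetate
Conditions: MeOH–CH2Cl2 (4:1), camphorsulfonic acid (10 mol %), 0 °C to rt, to constant anomer ratio; solid NaHCO3, filter; chromatography on neutral silica, fractions holding the C6 epimer returned to the same conditions
Reagents that add atoms: methanol, CO
Why: Acid-catalysed alkyl–oxygen ionisation of the tertiary, allylic anomeric ester gives a ring peroxycarbenium ion that methanol captures at C6 (transketalisation of a 6-oxy-3,6-dihydro-1,2-dioxin) with the O–O bond and C3 untouched, and because the methyl ketal re-ionises under the same acid the two C6 anomers interconvert, so that with little bias from the 1,4-related C3 substituent both are expected, the 6R anomer is separated by chromatography and the remainder is brought back to equilibrium for further crops.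

**Compound list**
1 | dimethyl (3E)-hex-3-enedioate | COC(=O)C/C=C/CC(=O)OC | starting material
2 | (3E)-6-methoxy-6-oxohex-3-enoic acid | OC(=O)C/C=C/CC(=O)OC | intermediate
3 | 1-bromohexadecane | CCCCCCCCCCCCCCCCBr | starting material
4 | hexadecylmagnesium bromide | CCCCCCCCCCCCCCCC[Mg]Br | intermediate
5 | methyl (3E)-6-chloro-6-oxohex-3-enoate | COC(=O)C/C=C/CC(Cl)=O | intermediate
6 | methyl (3E)-6-oxodocos-3-enoate | CCCCCCCCCCCCCCCCC(=O)C/C=C/CC(=O)OC | intermediate
7 | 2-methoxy-2-phenylacetic acid (one enantiomer; hand of the auxiliary not drawn here or in 8, 10 and 11) | COC(c1ccccc1)C(=O)O | starting material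
8 | 2-methoxy-2-phenylacetyl chloride | COC(c1ccccc1)C(Cl)=O | intermediate
9 | potassium (3E,5Z)-1-methoxy-1-oxodocosa-3,5-dien-6-olate | CCCCCCCCCCCCCCCC/C([O-])=C/C=C/CC(=O)OC.[K+] | intermediate
10 | methyl (3E,5Z)-6-[(2-methoxy-2-phenylacetyl)oxy]docosa-3,5-dienoate | CCCCCCCCCCCCCCCC/C(OC(=O)C(OC)c1ccccc1)=C/C=C/CC(=O)OC | intermediate
11 | methyl 2-{(3S,6R)-6-hexadecyl-6-[(2-methoxy-2-phenylacetyl)oxy]-3,6-dihydro-1,2-dioxin-3-yl}acetate | CCCCCCCCCCCCCCCC[C@]1(OC(=O)C(OC)c2ccccc2)C=C[C@H](CC(=O)OC)OO1 | intermediate
12 | methyl 2-[(3S,6R)-6-hexadecyl-6-methoxy-3,6-dihydro-1,2-dioxin-3-yl]acetate | CCCCCCCCCCCCCCCC[C@]1(OC)C=C[C@H](CC(=O)OC)OO1 | target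

**Totals**
Total step count: 7. Longest linear sequence: 5 steps (steps 1, 3, 5, 6, 7).

**Steps most likely to fail**

Step 6. The cycloaddition may lose to ene hydroperoxidation or dioxetane formation, or the facial bias may be too low for a useful amount of the 3S adduct. The fallback sets out from 6 and comes back at 12. Ketone 6 is photooxygenated in the ene mode (O2, tetraphenylporphyrin, CH2Cl2, light); abstraction of the doubly activated C5–H places the hydroperoxide at C3 and should give mainly racemic methyl (3RS,4E)-3-hydroperoxy-6-oxodocos-4-enoate F1. With (1R,2S)-2-phenylcyclohexyl prop-1-en-2-yl ether and catalytic PPTS, F1 is converted into two diastereomeric perketals, methyl (3S,4E)-6-oxo-3-{[2-{[(1R,2S)-2-phenylcyclohexyl]oxy}propan-2-yl]peroxy}docos-4-enoate F2 and methyl (3R,4E)-6-oxo-3-{[2-{[(1R,2S)-2-phenylcyclohexyl]oxy}propan-2-yl]peroxy}docos-4-enoate F3, which are separated by chromatography. Mild hydrolysis of F2 (AcOH, THF, H2O) should return methyl (3S,4E)-3-hydroperoxy-6-oxodocos-4-enoate F4. Irradiation isomerises the enone to methyl (3S,4Z)-3-hydroperoxy-6-oxodocos-4-enoate F5, which should close at once to the peroxy hemiketal methyl 2-[(3S,6RS)-6-hexadecyl-6-hydroxy-3,6-dihydro-1,2-dioxin-3-yl]acetate F6. Treatment of F6 with MeOH and catalytic camphorsulfonic acid should give 12, the C6 anomers being separated and re-equilibrated as in step 7.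

Step 7. Methanol capture may show little or adverse selectivity between the two faces of C6, ionisation of the anomeric ester may be slow, or the peroxycarbenium ion may fragment or be captured at C4. The fallback sets out from 6 and comes back at 12, with the methoxy group in place before the ring is made. Dienolate 9, generated from 6 as in step 5, is O-methylated with methyl triflate (THF–DMPU, −78 °C) to methyl (3E,5Z)-6-methoxydocosa-3,5-dienoate F7. Singlet-oxygen [4+2] cycloaddition of F7 then fixes the C3/C6 relative configuration by suprafacial addition and should give 12 as a racemate with its enantiomer methyl 2-[(3R,6S)-6-hexadecyl-6-methoxy-3,6-dihydro-1,2-dioxin-3-yl]acetate F8. F8 is removed by preparative chromatography on a chiral stationary phase (cellulose tris(3,5-dimethylphenylcarbamate)).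

Step 5. Deprotonation may give mixed enolate geometry, or acylation may go partly on carbon. The fallback sets out from 6 and comes back at 10. Ketone 6 is soft-enolised (Me3SiOTf, Et3N, CH2Cl2, 0 °C) to the thermodynamic methyl (3E,5Z)-6-[(trimethylsilyl)oxy]docosa-3,5-dienoate F9, which is purified and checked for geometry. KOtBu (THF, −78 °C) then releases dienolate 9 with the geometry fixed, and acylation with 8 should give 10.

**Further compounds**
F1 | step 6 | methyl (3RS,4E)-3-hydroperoxy-6-oxodocos-4-enoate | CCCCCCCCCCCCCCCCC(=O)/C=C/C(CC(=O)OC)OO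
F2 | step 6 | methyl (3S,4E)-6-oxo-3-{[2-{[(1R,2S)-2-phenylcyclohexyl]oxy}propan-2-yl]peroxy}docos-4-enoate | CCCCCCCCCCCCCCCCC(=O)/C=C/[C@H](CC(=O)OC)OOC(C)(C)O[C@@H]1CCCC[C@H]1c1ccccc1
F3 | step 6 | methyl (3R,4E)-6-oxo-3-{[2-{[(1R,2S)-2-phenylcyclohexyl]oxy}propan-2-yl]peroxy}docos-4-enoate | CCCCCCCCCCCCCCCCC(=O)/C=C/[C@@H](CC(=O)OC)OOC(C)(C)O[C@@H]1CCCC[C@H]1c1ccccc1
F4 | step 6 | methyl (3S,4E)-3-hydroperoxy-6-oxodocos-4-enoate | CCCCCCCCCCCCCCCCC(=O)/C=C/[C@H](CC(=O)OC)OO
F5 | step 6 | methyl (3S,4Z)-3-hydroperoxy-6-oxodocos-4-enoate | CCCCCCCCCCCCCCCCC(=O)/C=C\[C@H](CC(=O)OC)OO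
F6 | step 6 | methyl 2-[(3S,6RS)-6-hexadecyl-6-hydroxy-3,6-dihydro-1,2-dioxin-3-yl]acetate | CCCCCCCCCCCCCCCCC1(O)C=C[C@H](CC(=O)OC)OO1
F7 | step 7 | methyl (3E,5Z)-6-methoxydocosa-3,5-dienoate | CCCCCCCCCCCCCCCC/C(OC)=C/C=C/CC(=O)OC
F8 | step 7 | methyl 2-[(3R,6S)-6-hexadecyl-6-methoxy-3,6-dihydro-1,2-dioxin-3-yl]acetate | CCCCCCCCCCCCCCCC[C@@]1(OC)C=C[C@@H](CC(=O)OC)OO1
F9 | step 5 | methyl (3E,5Z)-6-[(trimethylsilyl)oxy]docosa-3,5-dienoate | CCCCCCCCCCCCCCCC/C(O[Si](C)(C)C)=C/C=C/CC(=O)OC
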